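The seven-membered ring is cut across C6–C5 and C8–C9 (benzo[7]annulene numbering: spiro carbon C5, CH2 C6, methine carbons C7–C9, aryl carbons C4a and C9a). This leaves a four-atom unit C9–C9a–C4a–C5, a biaryl whose aldehyde carbon C9 is electrophilic and whose ring B phenol para-carbon C5 is nucleophilic, and a three-carbon unit C6–C7–C8 that is nucleophilic at C8 and electrophilic at C6. A one-flask formal (4+3) annulation joins them: enantioselective allylboration of the aldehyde, then palladium-catalysed dearomative allylation of the phenol. The precursors are a biaryl hydroxy-aldehyde and a (Z)-2-(borylmethyl)but-2-enyl carbonate. Directed hydrogenation and invertive acetylation finish the route.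

Key step: step 5

Remark: ring A is the trimethoxybenzene ring and ring B the ring that ends as the dimethoxycyclohexadienone; compounds 1, 2, 4 and 5 are taken to be commercial.

Step 1
Reactants: 1 2-bromo-3,4,5-trimethoxybenzaldehyde; 2 2,6-dimethoxy-4-(4,4,5,5-tetramethyl-1,3,2-dioxaborolan-2-yl)phenol
Product: 3 2-(4-hydroxy-3,5-dimethoxyphenyl)-3,4,5-trimethoxybenzaldehyde
Conditions: Pd(OAc)2 (3 mol%), SPhos (6 mol%), K3PO4, toluene/H2O, 90 °C
Reagents that add atoms: none
Why: Suzuki–Miyaura coupling; the electron-rich biaryl phosphine should carry the di-ortho-substituted bromide, the free phenol is tolerated as its phenoxide, and no stereo-element arises because ring B is symmetric about the biaryl axis.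

Step 2
Reactants: 4 methyl but-2-ynoate; 5 2-(iodomethyl)-4,4,5,5-tetramethyl-1,3,2-dioxaborolane
Product: 7 methyl (Z)-2-[(4,4,5,5-tetramethyl-1,3,2-dioxaborolan-2-yl)methyl]but-2-enoate (methyl group trans to CH2B), via alkenylalane 6 (not isolated)
Conditions: iBu2AlH, HMPA, THF, 0 °C; then 5, 0 °C to rt
Reagents that add atoms: none
Why: Conjugate syn-hydroalumination of the ynoate places aluminium on C2 cis to the new C3–H, and C-alkylation of this alkenylalane by the α-iodoboronate (boron ate complex, then 1,2-migration with loss of iodide, a Matteson-type homologation) should keep that geometry, so that the methyl group ends trans to CH2B.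

Step 3
Reactants: 7 methyl (Z)-2-[(4,4,5,5-tetramethyl-1,3,2-dioxaborolan-2-yl)methyl]but-2-enoate
Product: 8 (Z)-2-[(4,4,5,5-tetramethyl-1,3,2-dioxaborolan-2-yl)methyl]but-2-en-1-ol
Conditions: iBu2AlH (2.2 equiv), CH2Cl2, −78 °C; aq. potassium sodium tartrate
Reagents that add atoms: none
Why: 1,2-Reduction of the enoate by diisobutylaluminium hydride at low temperature should give the allylic alcohol without touching the pinacol boronate or the alkene geometry.

Step 4
Reactants: 8 (Z)-2-[(4,4,5,5-tetramethyl-1,3,2-dioxaborolan-2-yl)methyl]but-2-en-1-ol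
Product: 9 methyl (Z)-2-[(4,4,5,5-tetramethyl-1,3,2-dioxaborolan-2-yl)methyl]but-2-en-1-yl carbonate
Conditions: ClCO2Me, pyridine, CH2Cl2, 0 °C
Reagents that add atoms: methyl chloroformate, COC(=O)Cl
Why: Acylation of the primary allylic alcohol with a chloroformate gives the allylic carbonate that later serves as the leaving group for zerovalent palladium.

Step 5
Reactants: 3 2-(4-hydroxy-3,5-dimethoxyphenyl)-3,4,5-trimethoxybenzaldehyde; 9 methyl (Z)-2-[(4,4,5,5-tetramethyl-1,3,2-dioxaborolan-2-yl)methyl]but-2-en-1-yl carbonate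
Product: 12 (8S,9S)-9-hydroxy-2,3,3',4,5'-pentamethoxy-8-methyl-7-methylidene-6,7,8,9-tetrahydrospiro[benzo[7]annulene-5,1'-cyclohexa-2',5'-dien]-4'-one, via acyclic pinacol borate 10 (not isolated), via spirocyclic pinacol borate 11 (not isolated)
Conditions: (S)-3,3'-bis(2,4,6-triisopropylphenyl)-1,1'-binaphthyl-2,2'-diyl hydrogen phosphate (10 mol%), 4 Å MS, toluene, −30 to 0 °C; then Pd(PPh3)4 (5 mol%), THF (dilution to 0.02 M), 40 °C, same flask; aq. NaHCO3 work-up
Reagents that add atoms: none
Why: Proposed new method: the chiral phosphoric acid activates boronate 9 and the aldehyde carbon C9 of 3 is attacked by the γ-carbon C8 through a closed six-membered chair transition state, which forms C8–C9 and leaves the C9 oxygen capped as pinacol borate 10 beside a new 2-substituted allylic carbonate; zerovalent palladium then ionises this carbonate, the methoxide released deprotonates the ring B phenol, and the phenoxide para-carbon C5 attacks a terminus of the allylpalladium complex, which forms C6–C5, turns ring B into the 2,6-dimethoxycyclohexadienone and closes the seven-membered ring. The closest known reaction types are the chiral-phosphoric-acid-catalysed allylboration of aromatic aldehydes, the palladium-catalysed intramolecular ipso-Friedel–Crafts allylic alkylation of para-substituted phenols and the ring-closing half of palladium trimethylenemethane (4+3) cycloadditions; their merger into one formal (4+3) annulation with a phenol para-carbon as the nucleophile is the untested part. The seven-membered ring closes in the trimethylenemethane mode: the nucleophile is tethered to the central allyl carbon C7, attack at either terminus gives the same product, and the other terminus remains as the exocyclic methylene on C7. C8 and C9 are set together in the allylboration, where the methyl group trans to CH2B in 9 sits equatorial in the chair and gives the anti (8S,9S) pair; the (S)-acid is chosen by analogy with benzaldehyde, for which the (R)-acid directs attack to the Re face, and the enantiomeric acid would be used should the sense be reversed here. The ring closure creates no stereocentre because ring B is symmetric and C5 is not stereogenic. The step needs carbon- over oxygen-alkylation, which rests on the C9 oxygen being held as a non-nucleophilic borate, on O-allylation of the phenol being reversible under palladium while C-allylation is not, and on the biaryl holding C5 within reach of the allyl terminus.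

Step 6
Reactants: 12 (8S,9S)-9-hydroxy-2,3,3',4,5'-pentamethoxy-8-methyl-7-methylidene-6,7,8,9-tetrahydrospiro[benzo[7]annulene-5,1'-cyclohexa-2',5'-dien]-4'-one
Product: 13 (7R,8S,9S)-9-hydroxy-2,3,3',4,5'-pentamethoxy-7,8-dimethyl-6,7,8,9-tetrahydrospiro[benzo[7]annulene-5,1'-cyclohexa-2',5'-dien]-4'-one
Conditions: [Ir(cod)(PCy3)(py)]PF6 (5 mol%), H2 (1 atm), CH2Cl2, 0 °C to rt
Reagents that add atoms: none
Why: Hydroxyl-directed homogeneous hydrogenation: the cationic iridium centre binds the C9 hydroxyl and the C7 exocyclic alkene on the same face and delivers hydrogen there, so that C7–H ends cis to the hydroxyl and the new C7 methyl trans to the C8 methyl (7R), while the trisubstituted, electron-poor dienone alkenes have no directing group and should not be reduced.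

Step 7
Reactants: 13 (7R,8S,9S)-9-hydroxy-2,3,3',4,5'-pentamethoxy-7,8-dimethyl-6,7,8,9-tetrahydrospiro[benzo[7]annulene-5,1'-cyclohexa-2',5'-dien]-4'-one
Product: 14 (7R,8S,9R)-2,3,3',4,5'-pentamethoxy-7,8-dimethyl-4'-oxo-6,7,8,9-tetrahydrospiro[benzo[7]annulene-5,1'-cyclohexa-2',5'-dien]-9-yl acetate (CNP0143674.1)
Conditions: PPh3, DIAD, AcOH, toluene, 0 °C to rt
Reagents that add atoms: acetic acid, CC(=O)O
Why: Mitsunobu esterification with acetic acid inverts C9 to the 9R acetate, and any leakage through the electron-rich benzylic cation should also be captured anti to the adjacent C8 methyl, which gives the same 8,9-trans product.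

Compound list
1 | 2-bromo-3,4,5-trimethoxybenzaldehyde | O=Cc1cc(OC)c(OC)c(OC)c1Br | starting material
2 | 2,6-dimethoxy-4-(4,4,5,5-tetramethyl-1,3,2-dioxaborolan-2-yl)phenol | COc1cc(cc(OC)c1O)B1OC(C)(C)C(C)(C)O1 | starting material
3 | 2-(4-hydroxy-3,5-dimethoxyphenyl)-3,4,5-trimethoxybenzaldehyde | O=Cc1cc(OC)c(OC)c(OC)c1-c1cc(OC)c(O)c(OC)c1 | intermediate
4 | methyl but-2-ynoate | CC#CC(=O)OC | starting material
5 | 2-(iodomethyl)-4,4,5,5-tetramethyl-1,3,2-dioxaborolane | ICB1OC(C)(C)C(C)(C)O1 | starting material
6 | methyl (E)-2-(diisobutylalumanyl)but-2-enoate (aluminium cis to C3–H; not isolated) | C/C=C(\C(=O)OC)[Al](CC(C)C)CC(C)C | intermediate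
7 | methyl (Z)-2-[(4,4,5,5-tetramethyl-1,3,2-dioxaborolan-2-yl)methyl]but-2-enoate | C/C=C(\C(=O)OC)CB1OC(C)(C)C(C)(C)O1 | intermediate
8 | (Z)-2-[(4,4,5,5-tetramethyl-1,3,2-dioxaborolan-2-yl)methyl]but-2-en-1-ol | C/C=C(\CO)CB1OC(C)(C)C(C)(C)O1 | intermediate
9 | methyl (Z)-2-[(4,4,5,5-tetramethyl-1,3,2-dioxaborolan-2-yl)methyl]but-2-en-1-yl carbonate | C/C=C(\COC(=O)OC)CB1OC(C)(C)C(C)(C)O1 | intermediate
10 | methyl (3S,4S)-4-[2-(4-hydroxy-3,5-dimethoxyphenyl)-3,4,5-trimethoxyphenyl]-3-methyl-2-methylidene-4-[(4,4,5,5-tetramethyl-1,3,2-dioxaborolan-2-yl)oxy]butyl carbonate (not isolated) | C=C(COC(=O)OC)[C@H](C)[C@H](OB1OC(C)(C)C(C)(C)O1)c1cc(OC)c(OC)c(OC)c1-c1cc(OC)c(O)c(OC)c1 | intermediate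
11 | (8S,9S)-2,3,3',4,5'-pentamethoxy-8-methyl-7-methylidene-9-[(4,4,5,5-tetramethyl-1,3,2-dioxaborolan-2-yl)oxy]-6,7,8,9-tetrahydrospiro[benzo[7]annulene-5,1'-cyclohexa-2',5'-dien]-4'-one (not isolated) | COC1=CC2(C=C(OC)C1=O)CC(=C)[C@H](C)[C@H](OB3OC(C)(C)C(C)(C)O3)c1cc(OC)c(OC)c(OC)c12 | intermediate
12 | (8S,9S)-9-hydroxy-2,3,3',4,5'-pentamethoxy-8-methyl-7-methylidene-6,7,8,9-tetrahydrospiro[benzo[7]annulene-5,1'-cyclohexa-2',5'-dien]-4'-one | COC1=CC2(C=C(OC)C1=O)CC(=C)[C@H](C)[C@H](O)c1cc(OC)c(OC)c(OC)c12 | intermediate
13 | (7R,8S,9S)-9-hydroxy-2,3,3',4,5'-pentamethoxy-7,8-dimethyl-6,7,8,9-tetrahydrospiro[benzo[7]annulene-5,1'-cyclohexa-2',5'-dien]-4'-one | COC1=CC2(C=C(OC)C1=O)C[C@@H](C)[C@H](C)[C@H](O)c1cc(OC)c(OC)c(OC)c12 | intermediate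
14 | (7R,8S,9R)-2,3,3',4,5'-pentamethoxy-7,8-dimethyl-4'-oxo-6,7,8,9-tetrahydrospiro[benzo[7]annulene-5,1'-cyclohexa-2',5'-dien]-9-yl acetate | COC1=CC2(C=C(OC)C1=O)C[C@@H](C)[C@H](C)[C@@H](OC(C)=O)c1cc(OC)c(OC)c(OC)c12 | target

Total step count: 7.
Longest linear sequence: 6 steps (4 to 7, 8, 9, 12, 13, 14).

Steps most likely to fail

Step 5. The seven-membered closure may be slow, so that the allylpalladium intermediate is diverted to intermolecular allylation or loses a proton to a diene. The borate cap may be exchanged by the methanol formed, which would open ring closure at the C9 oxygen to a tetrahydrofuran. The hindered, electron-rich aldehyde may also erode the enantioselectivity of the allylboration. The fallback sets out from compounds 3 and 9 and comes back at compound 12; it separates the two bond formations and replaces the borate cap by a silyl ether, each stage being an established reaction type run on an isolated compound. The same phosphoric-acid-catalysed allylboration with aqueous work-up should give methyl (3S,4S)-4-hydroxy-4-[2-(4-hydroxy-3,5-dimethoxyphenyl)-3,4,5-trimethoxyphenyl]-3-methyl-2-methylidenebutyl carbonate F1. TBSOTf and 2,6-lutidine should give its bis(tert-butyldimethylsilyl) ether F2. Pd(PPh3)4 with Bu4NF (1 equiv, THF, 0 °C) should unmask only the aryl silyl ether and close the ring by intramolecular ipso-Friedel–Crafts allylic alkylation to the tert-butyldimethylsilyl ether of 12 F3. HF·pyridine should then return 12.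

Step 7. The electron-rich, α-branched benzylic oxyphosphonium ion may ionise, which would lead to elimination towards C8=C9 or to incomplete inversion, and the hindered carbinol may react slowly. The fallback sets out from compound 13 and comes back at compound 14; it sets C9 by reagent control instead of substitution. Oxidation with the periodinane 1,1,1-triacetoxy-1,1-dihydro-1,2-benziodoxol-3(1H)-one should give (7R,8S)-2,3,3',4,5'-pentamethoxy-7,8-dimethyl-7,8-dihydrospiro[benzo[7]annulene-5,1'-cyclohexa-2',5'-diene]-4',9(6H)-dione F4. Corey–Bakshi–Shibata reduction with the (S)-methyl oxazaborolidine and catecholborane at −78 °C should give (7R,8S,9R)-9-hydroxy-2,3,3',4,5'-pentamethoxy-7,8-dimethyl-6,7,8,9-tetrahydrospiro[benzo[7]annulene-5,1'-cyclohexa-2',5'-dien]-4'-one F5; the aryl ketone is expected to be reduced in preference to the dienone carbonyl, which is flanked by two methoxy-bearing carbons. Ac2O, pyridine and DMAP should then give 14.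

Step 2. The α-alumino enoate may lose its geometry through its allenoate form before C-alkylation, or alkylation by the iodomethylboronate may be sluggish; either would erode the anti selectivity of step 5. The fallback sets out from compound 4 and comes back at compound 7; it fixes the geometry by a syn-hydrometalation whose product can be isolated. Pd(PPh3)4-catalysed hydrostannation with Bu3SnH should give methyl (E)-2-(tributylstannyl)but-2-enoate F6. Iododestannylation with I2 should give methyl (E)-2-iodobut-2-enoate F7 with retention. Suzuki–Miyaura coupling with bis(4,4,5,5-tetramethyl-1,3,2-dioxaborolan-2-yl)methane (Pd(P(t-Bu)3)2, K3PO4, dioxane/H2O, rt) should then give 7 with retention.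

Further compounds
F1 | step 5 | methyl (3S,4S)-4-hydroxy-4-[2-(4-hydroxy-3,5-dimethoxyphenyl)-3,4,5-trimethoxyphenyl]-3-methyl-2-methylidenebutyl carbonate | C=C(COC(=O)OC)[C@H](C)[C@H](O)c1cc(OC)c(OC)c(OC)c1-c1cc(OC)c(O)c(OC)c1
F2 | step 5 | bis(tert-butyldimethylsilyl) ether of F1 (secondary alcohol and phenol both silylated) | C=C(COC(=O)OC)[C@H](C)[C@H](O[Si](C)(C)C(C)(C)C)c1cc(OC)c(OC)c(OC)c1-c1cc(OC)c(O[Si](C)(C)C(C)(C)C)c(OC)c1
F3 | step 5 | (8S,9S)-9-[(tert-butyldimethylsilyl)oxy]-2,3,3',4,5'-pentamethoxy-8-methyl-7-methylidene-6,7,8,9-tetrahydrospiro[benzo[7]annulene-5,1'-cyclohexa-2',5'-dien]-4'-one | COC1=CC2(C=C(OC)C1=O)CC(=C)[C@H](C)[C@H](O[Si](C)(C)C(C)(C)C)c1cc(OC)c(OC)c(OC)c12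
F4 | step 7 | (7R,8S)-2,3,3',4,5'-pentamethoxy-7,8-dimethyl-7,8-dihydrospiro[benzo[7]annulene-5,1'-cyclohexa-2',5'-diene]-4',9(6H)-dione | COC1=CC2(C=C(OC)C1=O)C[C@@H](C)[C@H](C)C(=O)c1cc(OC)c(OC)c(OC)c12
F5 | step 7 | (7R,8S,9R)-9-hydroxy-2,3,3',4,5'-pentamethoxy-7,8-dimethyl-6,7,8,9-tetrahydrospiro[benzo[7]annulene-5,1'-cyclohexa-2',5'-dien]-4'-one | COC1=CC2(C=C(OC)C1=O)C[C@@H](C)[C@H](C)[C@@H](O)c1cc(OC)c(OC)c(OC)c12
F6 | step 2 | methyl (E)-2-(tributylstannyl)but-2-enoate | C/C=C(\C(=O)OC)[Sn](CCCC)(CCCC)CCCC
F7 | step 2 | methyl (E)-2-iodobut-2-enoate | C/C=C(\C(=O)OC)I
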